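**Retrosynthetic overview**

- Feature: in ring C (C1'–C6') the C1'=C2' double bond carries the coumarin on C1' and lies between the ketone carbons C3' and C6', and the quaternary carbinol C4' adjoins the C5' methylene. C3'–C2'–C1'–C6' is therefore a 2-aryl-1,4-dioxybutadiene and C4'–C5' a 2-oxyacrolein.
- 19 ⇐ triol 18 by oxidation at C3' and C6' as the last step. The benzoate is removed first, so no 4'-acyloxy-6'-ketone exists that could eliminate to the quinone. 18 ⇐ 16 ⇐ formyl-to-prenyl homologation of cycloadduct 13 by two Wittig reactions.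
- 13 ⇐ diene 8 + 2-(benzoyloxy)acrolein 12 by an enantioselective Diels–Alder reaction under chiral primary-ammonium catalysis (bonds C3'–C4' and C5'–C6'). Ring C is the only ring made; coumarin rings A and B come intact from 1.
- 8 ⇐ enal 7 (silyl dienol ether formation) ⇐ Stille coupling of 3-bromocoumarin 2 with stannane 5 (trans-hydrostannation of mono-silylated butynediol 4). 12 ⇐ dioxanone 9 (enol benzoate, then retro-hetero-Diels–Alder loss of acetone).

Key step: step 9

Assumption: ring C is numbered C1' (coumarin-bearing) to C6' as above; the enantiomer of the diamine that gives the 4'R series is fixed in a trial, and step 9 is written for it.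

**Route**

Step 1
Reactants: 1 7-methoxycoumarin
Product: 2 3-bromo-7-methoxycoumarin
Conditions: Br2 (1.05 equiv), NaOAc, AcOH, rt
Reagents that add atoms: bromine, BrBr
Why: Electrophilic bromination of the C3=C4 bond, which the 7-methoxy group makes electron-rich at C3 (donation through C4a and C4), followed by loss of the C3 proton to acetate.

Step 2
Reactants: 3 but-2-yne-1,4-diol
Product: 4 4-(tert-butyldimethylsilyloxy)but-2-yn-1-ol
Conditions: TBSCl (1 equiv), imidazole (1.2 equiv), 3 (3 equiv), DMF, 0 °C → rt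
Reagents that add atoms: tert-butyldimethylsilyl chloride, CC(C)(C)[Si](C)(C)Cl
Why: Statistical mono-silylation of a symmetrical diol used in excess; unreacted diol is washed out with water.

Step 3
Reactants: 4 4-(tert-butyldimethylsilyloxy)but-2-yn-1-ol
Product: 5 (Z)-4-(tert-butyldimethylsilyloxy)-2-(tributylstannyl)but-2-en-1-ol
Conditions: Bu3SnH (1.1 equiv), [Cp*RuCl]4 (1.25 mol%), CH2Cl2, rt
Reagents that add atoms: tributyltin hydride, CCCC[SnH](CCCC)CCCC
Why: Ruthenium-catalysed trans-hydrostannation of a propargylic alcohol, in which hydrogen bonding of the free hydroxyl to the chloride ligand steers tin to the alkyne carbon next to CH2OH; the alkene geometry is of no consequence because this double bond becomes the C2–C3 single bond of the diene.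

Step 4
Reactants: 2 3-bromo-7-methoxycoumarin; 5 (Z)-4-(tert-butyldimethylsilyloxy)-2-(tributylstannyl)but-2-en-1-ol
Product: 6 (E)-4-(tert-butyldimethylsilyloxy)-2-(7-methoxy-2-oxo-2H-chromen-3-yl)but-2-en-1-ol
Conditions: Pd2(dba)3 (2.5 mol%), AsPh3 (20 mol%), CuI (20 mol%), DMF, 50 °C
Reagents that add atoms: none
Why: Stille coupling in which the alpha-bromo enoate unit of 2 adds readily to zerovalent palladium and CuI speeds tin-to-palladium transfer from the alpha-branched stannane; fluoride-free conditions spare the silyl ether.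

Step 5
Reactants: 6 (E)-4-(tert-butyldimethylsilyloxy)-2-(7-methoxy-2-oxo-2H-chromen-3-yl)but-2-en-1-ol
Product: 7 (E)-4-(tert-butyldimethylsilyloxy)-2-(7-methoxy-2-oxo-2H-chromen-3-yl)but-2-enal
Conditions: MnO2 (15 equiv), CH2Cl2, rt
Reagents that add atoms: none
Why: MnO2 oxidation of a primary allylic alcohol to the enal, leaving silyl ether and coumarin untouched.

Step 6
Reactants: 7 (E)-4-(tert-butyldimethylsilyloxy)-2-(7-methoxy-2-oxo-2H-chromen-3-yl)but-2-enal
Product: 8 (1Z,3E)-1,4-bis(tert-butyldimethylsilyloxy)-2-(7-methoxy-2-oxo-2H-chromen-3-yl)buta-1,3-diene (both silyloxy groups trans to the C2–C3 bond)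
Conditions: TBSOTf (1.3 equiv), Et3N (2.5 equiv), CH2Cl2, −78 → 0 °C; filtration through Et3N-deactivated silica, used at once
Reagents that add atoms: tert-butyldimethylsilyl triflate, CC(C)(C)[Si](C)(C)OS(=O)(=O)C(F)(F)F
Why: Silyl dienol ether formation (O-silylation of the enal, then gamma-deprotonation at C4); the s-trans enal should place the C1 silyloxy group away from C3, and allylic 1,3-strain with the fully substituted C2 should place the C4 silyloxy group trans to C2, so both oxygens point outward, while any isomer with an inward silyloxy group is a poor diene and stays behind in step 9.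

Step 7
Reactants: 9 2,2-dimethyl-1,3-dioxan-5-one
Product: 11 2,2-dimethyl-4H-1,3-dioxin-5-yl benzoate, via potassium enolate 10 (not isolated)
Conditions: KHMDS (1.05 equiv), THF, −78 °C; then BzCl (1.1 equiv), −78 → 0 °C
Reagents that add atoms: benzoyl chloride, O=C(Cl)c1ccccc1
Why: O-acylation of a potassium enolate by an acid chloride (enol ester formation); the symmetrical ketone can give only one enolate.

Step 8
Reactants: 11 2,2-dimethyl-4H-1,3-dioxin-5-yl benzoate
Product: 12 2-(benzoyloxy)acrolein
Conditions: toluene, 110 °C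
Reagents that add atoms: none
Why: Retro-hetero-Diels–Alder reaction of the 4H-1,3-dioxin, which expels acetone and leaves the O1–C6–C5–C4 unit as the 2-acyloxy enal.

Step 9
Reactants: 8 (1Z,3E)-1,4-bis(tert-butyldimethylsilyloxy)-2-(7-methoxy-2-oxo-2H-chromen-3-yl)buta-1,3-diene; 12 2-(benzoyloxy)acrolein
Product: 13 (3'R,4'R,6'R)-4'-benzoyloxy-3',6'-bis(tert-butyldimethylsilyloxy)-4'-formyl-1'-(7-methoxy-2-oxo-2H-chromen-3-yl)cyclohex-1'-ene (formyl cis to both silyloxy groups)
Conditions: 1,1'-binaphthyl-2,2'-diamine (10 mol%; enantiomer chosen to give 13), Tf2NH (19 mol%), 12 (1.5 equiv), EtCN, −78 °C, slow addition of 8; aq. NaHCO3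
Reagents that add atoms: none
Why: Proposed new method: the primary amine of the diammonium salt condenses with aldehyde 12 to an alpha-benzoyloxy iminium ion, diene 8 adds to it in a concerted but asynchronous normal-demand [4+2] cycloaddition, and hydrolysis of the product iminium ion frees the catalyst; the closest known reaction type is the chiral primary-ammonium-catalysed Diels–Alder reaction of alpha-acyloxyacroleins with hydrocarbon dienes, not yet shown for an acid-labile bis(silyl enol ether) diene. Ring C is closed by this intermolecular cycloaddition, the two-carbon unit C4'–C5' adding suprafacially across the termini of the s-cis four-carbon unit, with the C5'–C6' bond more advanced than the C3'–C4' bond in the transition state. C4' is controlled by the catalyst, whose binaphthyl backbone shields one face of the iminium ion so that the diene reaches the face giving 4'R; C3' and C6' follow from the outward diene geometry (silyloxy groups cis) and from the endo position of the iminium carbon, and an exo adduct (3',6'-bis-epimer with the same 4'R centre) converges in step 15, where both centres become ketones. The regioselectivity needed is secured by the coumarin on diene C2: attack of the adjacent terminus on the dienophile CH2 puts developing positive charge on C2, where the 7-methoxycoumarin alkene stabilises it, and this orientation keeps the forming quaternary centre away from the bulky substituent. The step also needs the catalysed path to outrun protodesilylation of 8 and the uncatalysed racemic cycloaddition, hence tert-butyldimethylsilyl instead of trimethylsilyl ethers, −78 °C and slow addition of the diene.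

Step 10
Reactants: 13 (3'R,4'R,6'R)-4'-benzoyloxy-3',6'-bis(tert-butyldimethylsilyloxy)-4'-formyl-1'-(7-methoxy-2-oxo-2H-chromen-3-yl)cyclohex-1'-ene
Product: 14 (3'R,4'S,6'R)-4'-benzoyloxy-3',6'-bis(tert-butyldimethylsilyloxy)-4'-(2-methoxyvinyl)-1'-(7-methoxy-2-oxo-2H-chromen-3-yl)cyclohex-1'-ene (E/Z mixture at the enol ether; descriptor at C4' changes by priority only)
Conditions: Ph3P(CH2OMe)Cl (1.5 equiv), KHMDS (1.4 equiv), THF, 0 °C; then 13, −78 → 0 °C
Reagents that add atoms: (methoxymethyl)triphenylphosphonium chloride, COC[P+](c1ccccc1)(c1ccccc1)c1ccccc1.[Cl-]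
Why: Wittig reaction of the small, reactive methoxymethylene ylide with a neopentyl-type aldehyde that has no alpha hydrogen, so neither epimerisation nor elimination can occur; the aldehyde reacts far faster than benzoate or lactone.

Step 11
Reactants: 14 (3'R,4'S,6'R)-4'-benzoyloxy-3',6'-bis(tert-butyldimethylsilyloxy)-4'-(2-methoxyvinyl)-1'-(7-methoxy-2-oxo-2H-chromen-3-yl)cyclohex-1'-ene
Product: 15 (3'R,4'S,6'R)-4'-benzoyloxy-3',6'-bis(tert-butyldimethylsilyloxy)-4'-(2-oxoethyl)-1'-(7-methoxy-2-oxo-2H-chromen-3-yl)cyclohex-1'-ene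
Conditions: TsOH·H2O (0.2 equiv), acetone/H2O (10:1), 0 °C → rt; used crude
Reagents that add atoms: water, O
Why: Acid-catalysed enol ether hydrolysis (C-protonation, hydration of the oxocarbenium ion, loss of methanol), which is much faster than cleavage of the secondary silyl ethers under these mild conditions.

Step 12
Reactants: 15 (3'R,4'S,6'R)-4'-benzoyloxy-3',6'-bis(tert-butyldimethylsilyloxy)-4'-(2-oxoethyl)-1'-(7-methoxy-2-oxo-2H-chromen-3-yl)cyclohex-1'-ene
Product: 16 (3'R,4'R,6'R)-4'-benzoyloxy-3',6'-bis(tert-butyldimethylsilyloxy)-4'-(3-methylbut-2-enyl)-1'-(7-methoxy-2-oxo-2H-chromen-3-yl)cyclohex-1'-ene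
Conditions: Ph3P(iPr)I (1.6 equiv), KHMDS (1.5 equiv), THF, 0 °C; then 15, −78 → −20 °C
Reagents that add atoms: isopropyltriphenylphosphonium iodide, CC(C)[P+](c1ccccc1)(c1ccccc1)c1ccccc1.[I-]
Why: Wittig reaction with the isopropylidene ylide on an unhindered aldehyde, run cold and with preformed ylide so that carbonyl addition outruns E1cB loss of the beta-benzoate.

Step 13
Reactants: 16 (3'R,4'R,6'R)-4'-benzoyloxy-3',6'-bis(tert-butyldimethylsilyloxy)-4'-(3-methylbut-2-enyl)-1'-(7-methoxy-2-oxo-2H-chromen-3-yl)cyclohex-1'-ene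
Product: 17 (3'R,4'R,6'R)-4'-benzoyloxy-3',6'-dihydroxy-4'-(3-methylbut-2-enyl)-1'-(7-methoxy-2-oxo-2H-chromen-3-yl)cyclohex-1'-ene
Conditions: HF·pyridine, pyridine, THF, 0 °C → rt
Reagents that add atoms: none
Why: Fluoride-mediated desilylation in a buffered, weakly acidic medium, which leaves the benzoate, the prenyl group and the lactone alone and does not trigger acyl migration.

Step 14
Reactants: 17 (3'R,4'R,6'R)-4'-benzoyloxy-3',6'-dihydroxy-4'-(3-methylbut-2-enyl)-1'-(7-methoxy-2-oxo-2H-chromen-3-yl)cyclohex-1'-ene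
Product: 18 (3'R,4'R,6'R)-3',4',6'-trihydroxy-4'-(3-methylbut-2-enyl)-1'-(7-methoxy-2-oxo-2H-chromen-3-yl)cyclohex-1'-ene
Conditions: K2CO3 (0.3 equiv), MeOH, 0 °C → rt; aq. NH4Cl
Reagents that add atoms: none
Why: Base-catalysed methanolysis (transesterification) of the benzoate, eased by acyl migration to the neighbouring secondary 3'-hydroxyl; it is done while C6' is still an alcohol so no E1cB route to the quinone exists, and the mildly acidic work-up recloses any opened lactone.

Step 15
Reactants: 18 (3'R,4'R,6'R)-3',4',6'-trihydroxy-4'-(3-methylbut-2-enyl)-1'-(7-methoxy-2-oxo-2H-chromen-3-yl)cyclohex-1'-ene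
Product: 19 3-[(4R)-4-hydroxy-4-(3-methylbut-2-enyl)-3,6-dioxocyclohex-1-en-1-yl]-7-methoxy-2H-chromen-2-one (CNP0250763.1)
Conditions: IBX (3 equiv), DMSO, rt
Reagents that add atoms: none
Why: IBX oxidation of both secondary allylic alcohols to the ene-dione; the tertiary 4'-hydroxyl cannot be oxidised, IBX converts 1,2-diols to alpha-ketols without C–C cleavage, and the neutral medium should keep the beta-hydroxy ketone from dehydrating, so the 4'R centre set in step 9 is carried through unchanged.

**Compound list**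

1 | 7-methoxycoumarin (7-methoxy-2H-chromen-2-one) | COc1ccc2ccc(=O)oc2c1 | starting material
2 | 3-bromo-7-methoxycoumarin | COc1ccc2cc(Br)c(=O)oc2c1 | intermediate
3 | but-2-yne-1,4-diol | OCC#CCO | starting material
4 | 4-(tert-butyldimethylsilyloxy)but-2-yn-1-ol | OCC#CCO[Si](C)(C)C(C)(C)C | intermediate
5 | (Z)-4-(tert-butyldimethylsilyloxy)-2-(tributylstannyl)but-2-en-1-ol | OC/C(=C/CO[Si](C)(C)C(C)(C)C)[Sn](CCCC)(CCCC)CCCC | intermediate
6 | (E)-4-(tert-butyldimethylsilyloxy)-2-(7-methoxy-2-oxo-2H-chromen-3-yl)but-2-en-1-ol | OC/C(=C/CO[Si](C)(C)C(C)(C)C)c1cc2ccc(OC)cc2oc1=O | intermediate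
7 | (E)-4-(tert-butyldimethylsilyloxy)-2-(7-methoxy-2-oxo-2H-chromen-3-yl)but-2-enal | O=C/C(=C/CO[Si](C)(C)C(C)(C)C)c1cc2ccc(OC)cc2oc1=O | intermediate
8 | (1Z,3E)-1,4-bis(tert-butyldimethylsilyloxy)-2-(7-methoxy-2-oxo-2H-chromen-3-yl)buta-1,3-diene | CC(C)(C)[Si](C)(C)O/C=C/C(=C/O[Si](C)(C)C(C)(C)C)c1cc2ccc(OC)cc2oc1=O | intermediate
9 | 2,2-dimethyl-1,3-dioxan-5-one | CC1(C)OCC(=O)CO1 | starting material
10 | potassium 2,2-dimethyl-4H-1,3-dioxin-5-olate (not isolated) | CC1(C)OCC([O-])=CO1.[K+] | intermediate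
11 | 2,2-dimethyl-4H-1,3-dioxin-5-yl benzoate | CC1(C)OCC(OC(=O)c2ccccc2)=CO1 | intermediate
12 | 2-(benzoyloxy)acrolein | C=C(OC(=O)c1ccccc1)C=O | intermediate
13 | (3'R,4'R,6'R)-4'-benzoyloxy-3',6'-bis(tert-butyldimethylsilyloxy)-4'-formyl-1'-(7-methoxy-2-oxo-2H-chromen-3-yl)cyclohex-1'-ene | COc1ccc2cc(C3=C[C@@H](O[Si](C)(C)C(C)(C)C)[C@@](OC(=O)c4ccccc4)(C=O)C[C@H]3O[Si](C)(C)C(C)(C)C)c(=O)oc2c1 | intermediate
14 | (3'R,4'S,6'R)-4'-benzoyloxy-3',6'-bis(tert-butyldimethylsilyloxy)-4'-(2-methoxyvinyl)-1'-(7-methoxy-2-oxo-2H-chromen-3-yl)cyclohex-1'-ene (E/Z mixture) | COc1ccc2cc(C3=C[C@@H](O[Si](C)(C)C(C)(C)C)[C@@](OC(=O)c4ccccc4)(C=COC)C[C@H]3O[Si](C)(C)C(C)(C)C)c(=O)oc2c1 | intermediate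
15 | (3'R,4'S,6'R)-4'-benzoyloxy-3',6'-bis(tert-butyldimethylsilyloxy)-4'-(2-oxoethyl)-1'-(7-methoxy-2-oxo-2H-chromen-3-yl)cyclohex-1'-ene | COc1ccc2cc(C3=C[C@@H](O[Si](C)(C)C(C)(C)C)[C@@](OC(=O)c4ccccc4)(CC=O)C[C@H]3O[Si](C)(C)C(C)(C)C)c(=O)oc2c1 | intermediate
16 | (3'R,4'R,6'R)-4'-benzoyloxy-3',6'-bis(tert-butyldimethylsilyloxy)-4'-(3-methylbut-2-enyl)-1'-(7-methoxy-2-oxo-2H-chromen-3-yl)cyclohex-1'-ene | COc1ccc2cc(C3=C[C@@H](O[Si](C)(C)C(C)(C)C)[C@@](OC(=O)c4ccccc4)(CC=C(C)C)C[C@H]3O[Si](C)(C)C(C)(C)C)c(=O)oc2c1 | intermediate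
17 | (3'R,4'R,6'R)-4'-benzoyloxy-3',6'-dihydroxy-4'-(3-methylbut-2-enyl)-1'-(7-methoxy-2-oxo-2H-chromen-3-yl)cyclohex-1'-ene | COc1ccc2cc(C3=C[C@@H](O)[C@@](OC(=O)c4ccccc4)(CC=C(C)C)C[C@H]3O)c(=O)oc2c1 | intermediate
18 | (3'R,4'R,6'R)-3',4',6'-trihydroxy-4'-(3-methylbut-2-enyl)-1'-(7-methoxy-2-oxo-2H-chromen-3-yl)cyclohex-1'-ene | COc1ccc2cc(C3=C[C@@H](O)[C@@](O)(CC=C(C)C)C[C@H]3O)c(=O)oc2c1 | intermediate
19 | 3-[(4R)-4-hydroxy-4-(3-methylbut-2-enyl)-3,6-dioxocyclohex-1-en-1-yl]-7-methoxy-2H-chromen-2-one | COc1ccc2cc(C3=CC(=O)[C@@](O)(CC=C(C)C)CC3=O)c(=O)oc2c1 | target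

**Step count**

Total step count: 15. Longest linear sequence: 12 steps (steps 2–6 and 9–15, from 3).

**Steps most likely to fail**

Step 9. The ammonium salt may protonate the silyl enol ethers before cycloaddition, silyl transfer to triflimide may create an achiral silyl Lewis acid that drives a racemic pathway, or face discrimination may be poor. The fallback sets out from 8 and 12 and comes back at 13. The two are combined without catalyst in toluene at rt to 60 °C; thermal cycloaddition of 2-acyloxyacroleins with dienes is known chemistry. This should give the racemate, that is 13 together with its mirror image, the (3'S,4'S,6'S)-adduct F1. Preparative chromatography on a chiral stationary phase then separates the enantiomers, and 13 goes on to step 10.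

Step 12. The basic ylide may deprotonate alpha to the aldehyde and expel the beta-benzoate (E1cB) faster than it adds to the carbonyl. The fallback sets out from 15 and comes back at 16 without any base. Takai–Lombardo methylenation (Zn, CH2Br2, TiCl4, THF/CH2Cl2, 0 °C) should convert the aldehyde into the 4'-allyl compound F2. Cross-metathesis of F2 with excess 2-methylbut-2-ene and the second-generation Grubbs catalyst (H2IMes)(PCy3)Cl2Ru=CHPh in CH2Cl2 at 40 °C then gives the prenyl group of 16; the ring alkene and the coumarin alkene are too substituted and electron-poor to take part.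

Step 4. Tin-to-palladium transfer from the alpha-branched stannane may be slow, so that protodestannylation and homocoupling consume the partners. The fallback sets out from 5 and 2 and comes back at 6 with the polarity of the coupling reversed. Iododestannylation of 5 (I2, CH2Cl2, 0 °C) should give, with retention, (Z)-4-(tert-butyldimethylsilyloxy)-2-iodobut-2-en-1-ol F3. Miyaura borylation of 2 (B2pin2, PdCl2(dppf), KOAc, dioxane, 80 °C) should give 7-methoxy-3-(4,4,5,5-tetramethyl-1,3,2-dioxaborolan-2-yl)coumarin F4, used without storage. Suzuki coupling of F3 with F4 (Pd(PPh3)4, K3PO4, THF/H2O, 50 °C) then delivers 6.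

**Further compounds**

F1 | step 9 | (3'S,4'S,6'S)-4'-benzoyloxy-3',6'-bis(tert-butyldimethylsilyloxy)-4'-formyl-1'-(7-methoxy-2-oxo-2H-chromen-3-yl)cyclohex-1'-ene (mirror image of 13) | COc1ccc2cc(C3=C[C@H](O[Si](C)(C)C(C)(C)C)[C@](OC(=O)c4ccccc4)(C=O)C[C@@H]3O[Si](C)(C)C(C)(C)C)c(=O)oc2c1
F2 | step 12 | (3'R,4'R,6'R)-4'-allyl-4'-benzoyloxy-3',6'-bis(tert-butyldimethylsilyloxy)-1'-(7-methoxy-2-oxo-2H-chromen-3-yl)cyclohex-1'-ene | COc1ccc2cc(C3=C[C@@H](O[Si](C)(C)C(C)(C)C)[C@@](OC(=O)c4ccccc4)(CC=C)C[C@H]3O[Si](C)(C)C(C)(C)C)c(=O)oc2c1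
F3 | step 4 | (Z)-4-(tert-butyldimethylsilyloxy)-2-iodobut-2-en-1-ol | OC/C(I)=C/CO[Si](C)(C)C(C)(C)C
F4 | step 4 | 7-methoxy-3-(4,4,5,5-tetramethyl-1,3,2-dioxaborolan-2-yl)-2H-chromen-2-one | COc1ccc2cc(B3OC(C)(C)C(C)(C)O3)c(=O)oc2c1
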